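## Structural features

Larreantin (19) is a 2-methoxy-1,4-naphthoquinone. Ring A (C1, C2, C3, C4, C4a, C8a) is the quinone, with the methoxy group on C2 and a hydrogen on C3. Ring B (C4a, C5, C6, C7, C8, C8a) is the fused benzene ring. Ring B carries, in order, H on C5, a 4-hydroxy-3-methoxybenzyl group on C6, a methyl group on C7 and a 4-hydroxy-3-methoxyphenyl group on C8. The C8 aryl group is therefore peri to the C1 carbonyl, which is the carbonyl flanked by the methoxy-bearing C2. There is no stereocenter, and the C8–aryl bond is not a stable axis because the guaiacyl ring has no ortho substituent. The fragile groups are the methoxyquinone (a vinylogous ester and Michael acceptor, sensitive to bases, nucleophiles and reductants), the two free phenols, and the doubly benzylic CH2 on C6. The real difficulty is regiochemical: four contiguous, different positions on ring B, and an unsymmetrical ring A that must be oriented so that the methoxy side faces the aryl-bearing C8. The key step exploits the fact that C4a/C5, C6/C7 and C8/C8a can each be an alkyne, and that the first and third are linked through C4–C3–C2–C1 of ring A, already at the enedione oxidation level.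

## Logic of the disconnections

**19 ⇒ 18.** The two phenolic O–H bonds are traced back to O–Si bonds. The skeleton is not simplified, but the phenols are masked against the organolithium, Grignard and rhodium steps. The forward step must remove silicon without base, because a phenoxide next to a methoxyquinone invites addition and substitution.

**18 ⇒ 17 + 7.** The bonds C4a–C8a, C5–C6 and C7–C8 are cut, which opens rings A and B together and leaves three alkynes. Two rings and all four ring B substituents then come from two acyclic pieces with no later redox step. Atom mapping confirms the orientation: the carbonyl of 17 next to the methoxy carbon (C1) carries the aryl alkyne, so the aryl group ends on C8. The forward step demands that the acyl groups of 17 stay cis, that 17 does not react with itself through its terminal alkyne, and that 7 inserts with CH2Ar at C6. The design answers this as follows: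
- 17 is made in the step directly before, under neutral conditions, and used without chromatography.
- C5 is left as C–H: a silyl group there would reverse the steric bias and would be hard to remove from the arene.
- The catalyst carries no free phosphine, which could isomerise or add to the ynones.

**17 ⇒ 15.** The two carbonyl oxygens on C1 and C4 are merged into one ring oxygen bridging C1 and C4 (retro-oxidative ring opening of a furan). The ring fixes the cis relationship of the two acyl groups, and the labile enedione is replaced by a stable aromatic carrier. The forward step needs an oxidant that attacks the methoxyfuran before the alkynes or the guaiacyl ring and leaves nothing to separate.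

**15 ⇒ 14 ⇒ 12.** The C4a≡C5 triple bond is cut by removing C5 (one-carbon homologation of an aldehyde), then the C4–C4a bond is cut (formyl group on the furan). The terminal alkyne is thus installed without a halofuran and without a C-silyl group to remove later. The forward steps demand metalation at the one free α-position of the furan in 12.

**12 ⇒ 11 + 3.** The sp2–sp bond C1–C8a (furan C2 to alkyne) is cut. This separates the heterocycle from the aryl unit and makes the route convergent. The demand is that the electron-rich iodide 11 survives long enough to couple.

**11 ⇒ 9 ⇒ 8.** The C–I bond is cut back to C–H (deprotonation between the ring oxygen and the methoxy group), then the C–O bond of the methoxy group is cut back to C–Br. Both positions are addressed one at a time, so no regiochemical question arises.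

**3 ⇒ 2.** The aryl alkyne is cut between its two alkyne carbons: the inner carbon is the aldehyde carbon of 2. This lets one aldehyde serve both aryl units.

**7 ⇒ 5 + 6, 5 ⇒ 4 ⇒ 2 ⇒ 1.** The CH2–C(sp) bond is cut to a benzylic electrophile and a propynyl nucleophile, then C–Br to C–OH, C–OH to the aldehyde, and O–Si to the free phenol of 1. The demand is that the ionisable benzylic bromide 5 is coupled promptly.

## Other disconnections considered

**Alternative 1:** Ring B is cut at C7=C8 after stepping back to its 5,6-dihydro form. In the forward sense the keto ketone A2 (a diaryl ketone at C8 and a methyl ketone at C7) is coupled by low-valent titanium from TiCl3 (trivalent titanium) and Zn–Cu in a McMurry reaction, closing ring B as the racemic dihydronaphthalene A1.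
- *In favour:* every ring B substituent is placed by the connectivity of A2, so there is no orientation problem. On regiochemical certainty this plan is the better of the two.
- *Against:* the coupling must make a tetrasubstituted alkene from a diaryl ketone flanked by an ortho methoxy group, where stalling at the diol stage is a known risk. A1 still needs dehydrogenation, oxidative demethylation of ring A with (NH4)2Ce(NO3)6 (tetravalent cerium) in the presence of two other electron-rich rings, and debenzylation that must not touch the quinone. The C6 stereocenter is made only to be destroyed.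
- *Comparison:* the chosen plan forms three bonds and two rings at the final oxidation level and needs one step afterwards; this plan forms one bond and one ring and needs at least three, on top of a linear assembly of A2. It is clearly behind on step economy and ahead only on regiocontrol.

**Alternative 2:** Ring A is cut at C4–C4a. Heating the 4-aryl-4-hydroxy-3-methoxycyclobutenone A4 in xylene should open the four-membered ring electrocyclically; 6π closure of the ketene carbon onto C4a and tautomerisation then give the naphthalene-1,4-diol A3, which a mild oxidant would take to 18.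
- *In favour:* the orientation of ring A follows from which carbonyl the aryl nucleophile attacks, and only one ortho position (C4a) is free for closure. The step is thermal and metal-free. On ring A regiocontrol and mechanistic precedent this plan is the better one. It is the equal of the chosen plan in protecting groups and nearly so in redox economy (one oxidation).
- *Against:* ring B is not built but bought: A4 needs a benzene ring that already carries the C6 benzyl, C7 methyl and C8 aryl groups in 1,2,3 order next to a metalation site. That contiguously substituted arene is the actual problem of the target, moved into the starting material.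
- *Comparison:* the end game is comparable, but overall step count and convergence favour the chosen plan, which makes ring B and its substitution pattern in the same step as ring A.

**Alternative 3:** Ring B is cut at C5–C6 and C7–C8. Irradiation of the ortho-benzyl benzaldehyde A6 at 365 nm should trigger photoenolisation, and Diels–Alder trapping by the ynone A7 followed by acid-promoted loss of water would give the naphthalene A5.
- *In favour:* the donor hydroxyl of the photoenol and the polarised ynone dictate the orientation electronically, which is a firmer basis than the steric bias of the chosen plan; on this point it is the better one. It is the equal in convergence (two fragments joined late, forming two of the same ring B bonds) and needs no transition metal.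
- *Against:* A7 carries a β-methyl group and alkynes are slow dienophiles towards photoenols. Ring A must be prepared beforehand as the pentasubstituted A6. After the key step the C6 aroyl carbonyl must be reduced to CH2, ring A oxidised to the quinone beside other electron-rich rings, and the benzyl ethers removed.
- *Comparison:* it is mechanistically more predictable in orientation, but it arrives at the wrong oxidation level at two sites and is longer after the key step (three or more steps against one).

Key step: step 12

Remarks on the chemistry:
- Atom labels C1 to C8a follow the naphthoquinone numbering of 19 and are used for the corresponding atoms of all precursors.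
- Vanillin is taken as the common source of both guaiacyl units.
- Dimethyldioxirane is used as a freshly prepared acetone solution (from acetone and KHSO5).
- "Safe" is read as chemically reliable.

## Route

Step 1
Reactants: 1 vanillin (4-hydroxy-3-methoxybenzaldehyde)
Product: 2 4-(tert-butyldimethylsilyloxy)-3-methoxybenzaldehyde
Conditions: TBSCl, imidazole, CH2Cl2, 0 °C → rt
Reagents that add atoms: tert-butyldimethylsilyl chloride, CC(C)(C)[Si](C)(C)Cl
Why: Standard silylation of a phenol; the aryl silyl ether should tolerate the organolithium, Grignard, palladium and rhodium steps and is removable by fluoride at the end.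

Step 2
Reactants: 2 4-(tert-butyldimethylsilyloxy)-3-methoxybenzaldehyde
Product: 3 tert-butyl(4-ethynyl-2-methoxyphenoxy)dimethylsilane
Conditions: TMSCHN2, n-BuLi, THF, −78 °C; then 2, −78 °C → rt; H2O
Reagents that add atoms: trimethylsilyldiazomethane, C[Si](C)(C)C=[N+]=[N-]
Why: Colvin homologation: the lithiated diazomethane adds to the aldehyde, Peterson-type loss of silanolate and of dinitrogen gives an alkylidene carbene, and a 1,2-hydrogen shift should give the terminal alkyne. No protic base is present, so the aryl silyl ether is not endangered.

Step 3
Reactants: 2 4-(tert-butyldimethylsilyloxy)-3-methoxybenzaldehyde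
Product: 4 [4-(tert-butyldimethylsilyloxy)-3-methoxyphenyl]methanol
Conditions: NaBH4, MeOH/THF, 0 °C
Reagents that add atoms: none
Why: Borohydride reduction of an aryl aldehyde; short reaction at 0 °C should leave the silyl ether intact.

Step 4
Reactants: 4 [4-(tert-butyldimethylsilyloxy)-3-methoxyphenyl]methanol
Product: 5 [4-(bromomethyl)-2-methoxyphenoxy](tert-butyl)dimethylsilane
Conditions: CBr4, PPh3, CH2Cl2, 0 °C; short silica plug, used at once
Reagents that add atoms: carbon tetrabromide, BrC(Br)(Br)Br
Why: Appel reaction under neutral conditions, suited to an electron-rich benzylic alcohol whose bromide ionises easily and is therefore not stored.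

Step 5
Reactants: 5 [4-(bromomethyl)-2-methoxyphenoxy](tert-butyl)dimethylsilane; 6 1-propynylmagnesium bromide (CH3C≡CMgBr, THF solution)
Product: 7 tert-butyl[4-(but-2-yn-1-yl)-2-methoxyphenoxy]dimethylsilane
Conditions: CuBr·SMe2 (10 mol %), THF, 0 → 50 °C
Reagents that add atoms: none
Why: Copper-catalysed sp3–sp coupling of a benzylic bromide with an alkynyl Grignard reagent; a benzylic electrophile cannot give an allene, so the 2-butyne is formed unambiguously.

Step 6
Reactants: 8 3-bromofuran
Product: 9 3-methoxyfuran
Conditions: NaOMe, CuBr (10 mol %), MeOH/NMP, 100 °C; distillation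
Reagents that add atoms: sodium methoxide, C[O-].[Na+]
Why: Ullmann-type copper-catalysed methoxylation of a heteroaryl bromide; the volatile product is isolated by distillation.

Step 7
Reactants: 9 3-methoxyfuran
Product: 11 2-iodo-3-methoxyfuran, via 2-lithio-3-methoxyfuran 10 (not isolated)
Conditions: n-BuLi, THF, −78 → 0 °C; I2, THF, −78 °C; used crude, cold and in the dark
Reagents that add atoms: iodine, II
Why: Deprotonation goes to C2, the position that is both α to the ring oxygen and ortho to the methoxy group, and iodine quenches the aryllithium. Directed lithiation with electrophilic trapping.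

Step 8
Reactants: 11 2-iodo-3-methoxyfuran; 3 tert-butyl(4-ethynyl-2-methoxyphenoxy)dimethylsilane
Product: 12 tert-butyl{2-methoxy-4-[(3-methoxyfuran-2-yl)ethynyl]phenoxy}dimethylsilane
Conditions: Pd(PPh3)2Cl2 (3 mol %), CuI (5 mol %), Et3N, THF, rt
Reagents that add atoms: none
Why: Sonogashira coupling; a 2-iodofuran adds readily to zerovalent palladium at room temperature, so the labile iodide is consumed quickly.

Step 9
Reactants: 12 tert-butyl{2-methoxy-4-[(3-methoxyfuran-2-yl)ethynyl]phenoxy}dimethylsilane
Product: 14 5-{[4-(tert-butyldimethylsilyloxy)-3-methoxyphenyl]ethynyl}-4-methoxyfuran-2-carbaldehyde, via C5-lithiated furan 13 (not isolated)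
Conditions: n-BuLi, THF, −78 °C; DMF, −78 → 0 °C; H2O
Reagents that add atoms: N,N-dimethylformamide, CN(C)C=O
Why: The only remaining α-hydrogen of the furan (C5) is the most acidic C–H of 12, and the aryllithium is formylated by DMF. At −78 °C carbolithiation of the alkyne and attack at silicon should not compete.

Step 10
Reactants: 14 5-{[4-(tert-butyldimethylsilyloxy)-3-methoxyphenyl]ethynyl}-4-methoxyfuran-2-carbaldehyde
Product: 15 tert-butyl{4-[(5-ethynyl-3-methoxyfuran-2-yl)ethynyl]-2-methoxyphenoxy}dimethylsilane
Conditions: TMSCHN2, n-BuLi, THF, −78 °C; then 14, −78 °C → rt; H2O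
Reagents that add atoms: trimethylsilyldiazomethane, C[Si](C)(C)C=[N+]=[N-]
Why: Colvin homologation as in step 2, here on a furfural-type aldehyde; it delivers the terminal alkyne directly, so no C-silyl group has to be removed beside the aryl silyl ether.

Step 11
Reactants: 15 tert-butyl{4-[(5-ethynyl-3-methoxyfuran-2-yl)ethynyl]-2-methoxyphenoxy}dimethylsilane
Product: 17 (4E)-1-[4-(tert-butyldimethylsilyloxy)-3-methoxyphenyl]-4-methoxyoct-4-ene-1,7-diyne-3,6-dione (the two acyl groups cis), via furan 2,3-epoxide 16 (not isolated)
Conditions: dimethyldioxirane (1.05 equiv, acetone solution), CH2Cl2, −78 → −20 °C; evaporation below 0 °C, used at once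
Reagents that add atoms: dimethyldioxirane, CC1(C)OO1
Why: Oxygen transfer to the electron-rich methoxy-substituted C2=C3 bond of the furan should give 16, which opens spontaneously to the 1,4-dicarbonyl compound; attack at the other furan double bond would converge on the same product. Because both carbonyl carbons were held by the ring oxygen, the enedione is formed with its acyl groups cis (known oxidative opening of 2,5-disubstituted furans). Acetone is the only by-product, so 17 needs no chromatography.

Step 12
Reactants: 17 (4E)-1-[4-(tert-butyldimethylsilyloxy)-3-methoxyphenyl]-4-methoxyoct-4-ene-1,7-diyne-3,6-dione; 7 tert-butyl[4-(but-2-yn-1-yl)-2-methoxyphenoxy]dimethylsilane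
Product: 18 larreantin bis(tert-butyldimethylsilyl) ether, 6-[4-(tert-butyldimethylsilyloxy)-3-methoxybenzyl]-8-[4-(tert-butyldimethylsilyloxy)-3-methoxyphenyl]-2-methoxy-7-methylnaphthalene-1,4-dione
Conditions: [Rh(cod)2]BF4 (10 mol %), rac-BINAP (10 mol %), H2 then Ar, CH2Cl2, rt; 17 added over 2 h to 7 (3 equiv)
Reagents that add atoms: none
Why: The cationic monovalent rhodium–BINAP fragment, freed from cod by hydrogenation, binds both ynone alkynes of 17 and couples them oxidatively to a trivalent rhodacyclopentadiene with rhodium on C5 and C8; this forms C4a–C8a and closes ring A as the six-membered enedione ring by intramolecular alkyne–alkyne coupling across the four-carbon tether. Alkyne 7 then coordinates and inserts into a Rh–C bond, and C–C reductive elimination forms C5–C6 and C7–C8, closing ring B as a benzene ring in an overall (2+2+2) cycloaddition and returning monovalent rhodium. The closest known reaction type is the rhodium- or iridium-catalysed (2+2+2) cycloaddition of 1,2-bis(propiolyl)arenes with monoalkynes to anthraquinones; here the arene of the tether is replaced by the cis C2=C3 bond, which likewise holds the two ynones within bonding distance. No stereocenter is formed, and the C8–aryl bond is not a stable axis. Cross- over homo-trimerisation is favoured by the intramolecular first coupling, by slow addition of 17 and by an excess of the internal alkyne 7, which is not expected to trimerise by itself. The step needs the CH2Ar end of 7 at C6: the larger end should avoid the aryl-bearing C8 terminus and bond next to the unsubstituted C5, a bias that is only moderate for CH2Ar against CH3. The cis geometry is protected by a 1:1 ligand-to-rhodium ratio (no free phosphine) and by the absence of acid and base, and the product is already at the quinone oxidation level.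

Step 13
Reactants: 18 larreantin bis(tert-butyldimethylsilyl) ether
Product: 19 larreantin, 6-(4-hydroxy-3-methoxybenzyl)-8-(4-hydroxy-3-methoxyphenyl)-2-methoxy-7-methylnaphthalene-1,4-dione
Conditions: HF·pyridine, THF/pyridine, 0 °C → rt
Reagents that add atoms: none
Why: Fluoride cleavage of both aryl silyl ethers; the weakly acidic, buffered reagent avoids the phenoxide that a basic fluoride source would generate next to the methoxyquinone.

## Compound list

1 | vanillin (4-hydroxy-3-methoxybenzaldehyde) | COc1cc(C=O)ccc1O | starting material
2 | 4-(tert-butyldimethylsilyloxy)-3-methoxybenzaldehyde | COc1cc(C=O)ccc1O[Si](C)(C)C(C)(C)C | intermediate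
3 | tert-butyl(4-ethynyl-2-methoxyphenoxy)dimethylsilane | C#Cc1ccc(O[Si](C)(C)C(C)(C)C)c(OC)c1 | intermediate
4 | [4-(tert-butyldimethylsilyloxy)-3-methoxyphenyl]methanol | OCc1ccc(O[Si](C)(C)C(C)(C)C)c(OC)c1 | intermediate
5 | [4-(bromomethyl)-2-methoxyphenoxy](tert-butyl)dimethylsilane | BrCc1ccc(O[Si](C)(C)C(C)(C)C)c(OC)c1 | intermediate
6 | 1-propynylmagnesium bromide | CC#C[Mg]Br | starting material
7 | tert-butyl[4-(but-2-yn-1-yl)-2-methoxyphenoxy]dimethylsilane | CC#CCc1ccc(O[Si](C)(C)C(C)(C)C)c(OC)c1 | intermediate
8 | 3-bromofuran | Brc1ccoc1 | starting material
9 | 3-methoxyfuran | COc1ccoc1 | intermediate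
10 | 2-lithio-3-methoxyfuran (not isolated) | [Li]c1occc1OC | intermediate
11 | 2-iodo-3-methoxyfuran | COc1ccoc1I | intermediate
12 | tert-butyl{2-methoxy-4-[(3-methoxyfuran-2-yl)ethynyl]phenoxy}dimethylsilane | COc1ccoc1C#Cc1ccc(O[Si](C)(C)C(C)(C)C)c(OC)c1 | intermediate
13 | C5-lithiated furan, tert-butyl{4-[(5-lithio-3-methoxyfuran-2-yl)ethynyl]-2-methoxyphenoxy}dimethylsilane (not isolated) | COc1cc([Li])oc1C#Cc1ccc(O[Si](C)(C)C(C)(C)C)c(OC)c1 | intermediate
14 | 5-{[4-(tert-butyldimethylsilyloxy)-3-methoxyphenyl]ethynyl}-4-methoxyfuran-2-carbaldehyde | COc1cc(C=O)oc1C#Cc1ccc(O[Si](C)(C)C(C)(C)C)c(OC)c1 | intermediate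
15 | tert-butyl{4-[(5-ethynyl-3-methoxyfuran-2-yl)ethynyl]-2-methoxyphenoxy}dimethylsilane | COc1cc(C#C)oc1C#Cc1ccc(O[Si](C)(C)C(C)(C)C)c(OC)c1 | intermediate
16 | furan 2,3-epoxide, 1-{[4-(tert-butyldimethylsilyloxy)-3-methoxyphenyl]ethynyl}-3-ethynyl-5-methoxy-2,6-dioxabicyclo[3.1.0]hex-3-ene (racemic, not isolated) | COC12OC1(C#Cc1ccc(O[Si](C)(C)C(C)(C)C)c(OC)c1)OC(C#C)=C2 | intermediate
17 | (4E)-1-[4-(tert-butyldimethylsilyloxy)-3-methoxyphenyl]-4-methoxyoct-4-ene-1,7-diyne-3,6-dione (acyl groups cis) | C#CC(=O)/C=C(OC)\C(=O)C#Cc1ccc(O[Si](C)(C)C(C)(C)C)c(OC)c1 | intermediate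
18 | larreantin bis(tert-butyldimethylsilyl) ether | COC1=CC(=O)c2cc(Cc3ccc(O[Si](C)(C)C(C)(C)C)c(OC)c3)c(C)c(-c3ccc(O[Si](C)(C)C(C)(C)C)c(OC)c3)c2C1=O | intermediate
19 | larreantin | COC1=CC(=O)c2cc(Cc3ccc(O)c(OC)c3)c(C)c(-c3ccc(O)c(OC)c3)c2C1=O | target

## Step count and least certain steps

Total step count: 13. Longest linear sequence: 8 steps (steps 6 to 13 from 8; equally steps 1, 2 and 8 to 13 from 1).

**Step 12 (key step).** The most likely failure is insertion of 7 in both orientations, because a methyl group and a primary benzyl group differ little in size. Loss of 17 by self-oligomerisation through its terminal ynone before it cyclises is the second concern. The fallback enlarges the benzylic end of the alkyne and removes the extra oxygen afterwards.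
- Setting out from 2 and 6, Grignard addition (THF, −78 → 0 °C) should give 1-[4-(tert-butyldimethylsilyloxy)-3-methoxyphenyl]but-2-yn-1-ol F1.
- Silylation (Et3SiCl, imidazole, CH2Cl2) gives tert-butyl{2-methoxy-4-[1-(triethylsilyloxy)but-2-yn-1-yl]phenoxy}dimethylsilane F2.
- Cyclotrimerisation of F2 with 17 under the conditions of step 12 should give 6-{[4-(tert-butyldimethylsilyloxy)-3-methoxyphenyl](triethylsilyloxy)methyl}-8-[4-(tert-butyldimethylsilyloxy)-3-methoxyphenyl]-2-methoxy-7-methylnaphthalene-1,4-dione F3. The branched, silyloxy-bearing end has a much stronger steric reason to bond next to C5–H.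
- Ionic hydrogenation of the doubly benzylic silyl ether (Et3SiH, CF3CO2H, CH2Cl2, 0 °C) removes the oxygen and comes back to the route at 18.

**Step 11.** The most likely failure is loss of 17 during its formation or concentration: cis-to-trans isomerisation, hydration of the ynones, or further oxidation of the alkynes by excess oxidant. The fallback replaces oxygen-atom transfer by a cycloaddition–reduction sequence.
- Setting out from 15, photooxygenation (O2, hν, methylene blue, CH2Cl2, −78 °C) should add singlet oxygen across the furan to give the endoperoxide 4-ethynyl-6-methoxy-1-{[4-(tert-butyldimethylsilyloxy)-3-methoxyphenyl]ethynyl}-2,3,7-trioxabicyclo[2.2.1]hept-5-ene F4.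
- Reduction of the O–O bond with Me2S at −78 °C lets it open to the cis-enedione, coming back to the route at 17.

**Step 7 (with the use of 11 in step 8).** The most likely failure is decomposition of the α-iodo enol ether 11 (loss of iodine, polymerisation) before it couples. The fallback avoids any halofuran by reversing the polarity of the coupling.
- Setting out from 3, bromination (NBS, AgNO3 cat., acetone) should give [4-(bromoethynyl)-2-methoxyphenoxy](tert-butyl)dimethylsilane F5.
- Setting out from 9 through 10, transmetalation with ZnCl2 gives (3-methoxyfuran-2-yl)zinc chloride F6.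
- Negishi-type coupling of F6 with F5 (Pd(PPh3)4, THF, rt) comes back to the route at 12, replacing steps 7 and 8.

**Step 9.** The most likely failure is deprotonation at the wrong site (C4 next to the methoxy group, or the guaiacyl ring) or addition of butyllithium across the alkyne. The fallback replaces deprotonation by electrophilic substitution: Vilsmeier–Haack formylation of 12 (POCl3, DMF, 0 °C; aqueous NaOAc) should attack the only free α-position, C5, and comes back to the route at 14 without any new isolated compound.

## Further compounds

F1 | step 12 | 1-[4-(tert-butyldimethylsilyloxy)-3-methoxyphenyl]but-2-yn-1-ol (racemic) | CC#CC(O)c1ccc(O[Si](C)(C)C(C)(C)C)c(OC)c1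
F2 | step 12 | tert-butyl{2-methoxy-4-[1-(triethylsilyloxy)but-2-yn-1-yl]phenoxy}dimethylsilane (racemic) | CC#CC(O[Si](CC)(CC)CC)c1ccc(O[Si](C)(C)C(C)(C)C)c(OC)c1
F3 | step 12 | 6-{[4-(tert-butyldimethylsilyloxy)-3-methoxyphenyl](triethylsilyloxy)methyl}-8-[4-(tert-butyldimethylsilyloxy)-3-methoxyphenyl]-2-methoxy-7-methylnaphthalene-1,4-dione (racemic) | COC1=CC(=O)c2cc(C(O[Si](CC)(CC)CC)c3ccc(O[Si](C)(C)C(C)(C)C)c(OC)c3)c(C)c(-c3ccc(O[Si](C)(C)C(C)(C)C)c(OC)c3)c2C1=O
F4 | step 11 | 4-ethynyl-6-methoxy-1-{[4-(tert-butyldimethylsilyloxy)-3-methoxyphenyl]ethynyl}-2,3,7-trioxabicyclo[2.2.1]hept-5-ene (racemic) | COC1=CC2(C#C)OOC1(C#Cc1ccc(O[Si](C)(C)C(C)(C)C)c(OC)c1)O2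
F5 | step 7 | [4-(bromoethynyl)-2-methoxyphenoxy](tert-butyl)dimethylsilane | BrC#Cc1ccc(O[Si](C)(C)C(C)(C)C)c(OC)c1
F6 | step 7 | (3-methoxyfuran-2-yl)zinc chloride | COc1ccoc1[Zn]Cl
F0 | step 9 | none | none
A1 | alternative 1 | 6-(4-benzyloxy-3-methoxybenzyl)-8-(4-benzyloxy-3-methoxyphenyl)-1,2,4-trimethoxy-7-methyl-5,6-dihydronaphthalene (racemic, one enantiomer drawn) | COc1cc(OC)c2C[C@@H](Cc3ccc(OCc4ccccc4)c(OC)c3)C(C)=C(c3ccc(OCc4ccccc4)c(OC)c3)c2c1OC
A2 | alternative 1 | 4-[2-(4-benzyloxy-3-methoxybenzoyl)-3,4,6-trimethoxyphenyl]-3-(4-benzyloxy-3-methoxybenzyl)butan-2-one (racemic) | COc1cc(OC)c(CC(Cc2ccc(OCc3ccccc3)c(OC)c2)C(C)=O)c(C(=O)c2ccc(OCc3ccccc3)c(OC)c2)c1OC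
A3 | alternative 2 | 6-[4-(tert-butyldimethylsilyloxy)-3-methoxybenzyl]-8-[4-(tert-butyldimethylsilyloxy)-3-methoxyphenyl]-2-methoxy-7-methylnaphthalene-1,4-diol | COc1cc(O)c2cc(Cc3ccc(O[Si](C)(C)C(C)(C)C)c(OC)c3)c(C)c(-c3ccc(O[Si](C)(C)C(C)(C)C)c(OC)c3)c2c1O
A4 | alternative 2 | 4-{4-[4-(tert-butyldimethylsilyloxy)-3-methoxybenzyl]-2-[4-(tert-butyldimethylsilyloxy)-3-methoxyphenyl]-3-methylphenyl}-4-hydroxy-3-methoxycyclobut-2-en-1-one (racemic) | O=C1C=C(OC)C1(O)c1ccc(Cc2ccc(O[Si](C)(C)C(C)(C)C)c(OC)c2)c(C)c1-c1ccc(O[Si](C)(C)C(C)(C)C)c(OC)c1
A5 | alternative 3 | 6-(4-benzyloxy-3-methoxybenzoyl)-8-(4-benzyloxy-3-methoxyphenyl)-1,2,4-trimethoxy-7-methylnaphthalene | COc1cc(OC)c2cc(C(=O)c3ccc(OCc4ccccc4)c(OC)c3)c(C)c(-c3ccc(OCc4ccccc4)c(OC)c3)c2c1OC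
A6 | alternative 3 | 2-(4-benzyloxy-3-methoxybenzyl)-3,4,6-trimethoxybenzaldehyde | COc1cc(OC)c(C=O)c(Cc2ccc(OCc3ccccc3)c(OC)c2)c1OC
A7 | alternative 3 | 1-(4-benzyloxy-3-methoxyphenyl)but-2-yn-1-one | CC#CC(=O)c1ccc(OCc2ccccc2)c(OC)c1
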